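**Plan**

- Numbering (elemane): ring C5–C10; C10 carries methyl C14 and vinyl C1=C2; C5 carries the acrylic acid C4(=C3)–C15; lactone O6–C12(=O)–C11(=C13)–C7; angelate on O8; β is the face of the C10 methyl group.
- Enabling feature: C10 is a quaternary ring carbon that bears a vinyl group and is linked through the ring CH2 C9 to the oxygenated C8. A carbon with two vinyl groups plus a C8 enol ether can therefore close the ring at C8=C9 by metathesis: one vinyl becomes C9, the other stays as C1=C2.
- Cuts, in retrosynthetic order: O8–angeloyl and the C15 ester; C11=C13; C8=C9 (cyclohexene); O6–C12 and C6–C7 (aldol–lactonisation); C5–C10 ([3,3] shift); the two ester bonds of an itaconate.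
- Forward: the chain is made by Ireland–Claisen rearrangement of a dienyl itaconate, the γ-lactone by Mukaiyama aldol–lactonisation with a levulinate enol ether, the cyclohexene by ring-closing metathesis, then C8 and C11 are adjusted.
- Stereochemistry: C5 from a chiral boron reagent in the Claisen step; C6 by Felkin–Anh addition; C7 by equilibration to the trans-lactone; C10 by catalyst-controlled choice between the two vinyl groups; C8 by equatorial hydride delivery.

Key step: step 10

Assumption: the antipode written for the chiral boron reagent (the (R,R)-diazaborolidine in step 4) is taken as the one that gives (5R); its sense is checked on a small batch and the enantiomeric reagent is used if it proves opposite. For the aryloxide of the molybdenum complex in step 10, a small batch settles which antipode gives the 10β-methyl ring.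

**Route**

Step 1
Reactants: 1 (2Z)-3-methylpent-2-en-4-yn-1-ol
Product: 2 (2Z)-3-methylpenta-2,4-dien-1-ol
Conditions: H2 (1 atm), Pd/CaCO3 poisoned with Pb(OAc)2 (Lindlar catalyst), quinoline, EtOAc, 20 °C, stopped after one equivalent of H2
Reagents that add atoms: none
Why: Lindlar semi-hydrogenation stops a terminal alkyne at the alkene, so the enynol should give the dienol that later supplies one of the two vinyl groups of C10.

Step 2
Reactants: 2 (2Z)-3-methylpenta-2,4-dien-1-ol; 3 itaconic anhydride
Product: 4 4-[(2Z)-3-methylpenta-2,4-dien-1-yl] hydrogen 2-methylidenebutanedioate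
Conditions: toluene, 50 °C, no base
Reagents that add atoms: none
Why: Uncatalysed alcoholysis of itaconic anhydride takes place at the unconjugated carbonyl, which should put the dienyl ester on the CH2CO2 arm and leave the acrylic acid free, while the (Z)-diene is a poor Diels–Alder partner and the absence of base avoids isomerisation to citraconic anhydride.

Step 3
Reactants: 4 4-[(2Z)-3-methylpenta-2,4-dien-1-yl] hydrogen 2-methylidenebutanedioate
Product: 5 1-tert-butyl 4-[(2Z)-3-methylpenta-2,4-dien-1-yl] 2-methylidenebutanedioate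
Conditions: tert-butyl 2,2,2-trichloroacetimidate, CH2Cl2–cyclohexane, 20 °C
Reagents that add atoms: tert-butyl 2,2,2-trichloroacetimidate, CC(C)(C)OC(=N)C(Cl)(Cl)Cl
Why: O-Alkylation of a carboxylic acid by the trichloroacetimidate is promoted by the substrate acid itself, so the acrylic acid should be esterified without a Lewis acid that could ionise the dienyl ester.

Step 4
Reactants: 5 1-tert-butyl 4-[(2Z)-3-methylpenta-2,4-dien-1-yl] 2-methylidenebutanedioate
Product: 8 (2R)-2-[1-(tert-butoxycarbonyl)ethenyl]-3-ethenyl-3-methylpent-4-enoic acid, via boron ketene acetal 6 (not isolated), via acyloxyborane 7 (not isolated)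
Conditions: (4R,5R)-2-bromo-4,5-diphenyl-1,3-bis[3,5-bis(trifluoromethyl)phenylsulfonyl]-1,3,2-diazaborolidine (1.3 equiv), Et3N, toluene–hexane, −78 °C, then −20 to 4 °C; aq. HCl
Reagents that add atoms: none
Why: In this enantioselective Ireland–Claisen rearrangement the CH2 between the two ester arms is the only enolisable position, the chair [3,3] shift of the chiral boron ketene acetal joins C5 to the methyl-bearing diene carbon and so creates the divinyl carbon C10, and the C2-symmetric diazaborolidine selects the enolate face that gives (5R), a reagent type known to work for allyl esters that enolise to dienolates.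

Step 5
Reactants: 8 (2R)-2-[1-(tert-butoxycarbonyl)ethenyl]-3-ethenyl-3-methylpent-4-enoic acid
Product: 10 tert-butyl (3R)-4-ethenyl-3-(hydroxymethyl)-4-methyl-2-methylidenehex-5-enoate, via acyl imidazolide 9 (not isolated)
Conditions: 1,1'-carbonyldiimidazole, THF, 20 °C; then NaBH4, H2O, 0 °C; used without delay
Reagents that add atoms: none
Why: Borohydride reduces the acyl imidazolide of a hindered acid to the primary alcohol and should leave the tert-butyl acrylate, the vinyl groups and C5 untouched.

Step 6
Reactants: 10 tert-butyl (3R)-4-ethenyl-3-(hydroxymethyl)-4-methyl-2-methylidenehex-5-enoate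
Product: 11 tert-butyl (3R)-4-ethenyl-3-formyl-4-methyl-2-methylidenehex-5-enoate
Conditions: Dess–Martin periodinane, NaHCO3, CH2Cl2, 0 to 20 °C; used at once
Reagents that add atoms: none
Why: Buffered Dess–Martin oxidation gives the aldehyde under neutral conditions, which matters because C5–H is α to the formyl group and allylic, so acid or base could epimerise it or move the double bond into conjugation.

Step 7
Reactants: 12 methyl levulinate
Product: 13 methyl (3Z)-4-(trimethylsilyloxy)pent-3-enoate
Conditions: Me3SiCl, Et3N, DMF, 80 °C; distilled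
Reagents that add atoms: chlorotrimethylsilane, C[Si](C)(C)Cl
Why: Enol silylation under equilibrating conditions favours the more substituted enol ether, which places the nucleophilic carbon at C3 of the levulinate (the future C7), and the minor terminal isomer cannot lead to a γ-lactone and is removed after step 8.

Step 8
Reactants: 11 tert-butyl (3R)-4-ethenyl-3-formyl-4-methyl-2-methylidenehex-5-enoate; 13 methyl (3Z)-4-(trimethylsilyloxy)pent-3-enoate
Product: 15 tert-butyl (3R)-3-[(2R,3S)-3-acetyl-5-oxooxolan-2-yl]-4-ethenyl-4-methyl-2-methylidenehex-5-enoate, via aldol hydroxy ester 14 (not isolated)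
Conditions: BF3·OEt2, CH2Cl2, −78 °C; aq. NaHCO3; crude: PPTS (5 mol%), CH2Cl2, 20 °C, then DBU (0.3 equiv), 0 to 20 °C
Reagents that add atoms: none
Why: The Mukaiyama aldol addition through an open transition state should follow the Felkin–Anh model (quaternary C10 anti to the nucleophile, acrylate inside) and so set (6R), the C6 hydroxyl then closes the γ-lactone on the methyl ester in preference to the hindered tert-butyl ester, and DBU equilibrates the ketone α-carbon C7 to the more stable trans-disubstituted lactone whatever the syn/anti outcome of the addition.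

Step 9
Reactants: 15 tert-butyl (3R)-3-[(2R,3S)-3-acetyl-5-oxooxolan-2-yl]-4-ethenyl-4-methyl-2-methylidenehex-5-enoate
Product: 16 tert-butyl (3R)-4-ethenyl-4-methyl-2-methylidene-3-{(2R,3S)-5-oxo-3-[1-(triethylsilyloxy)ethenyl]oxolan-2-yl}hex-5-enoate
Conditions: LiN(SiMe3)2, THF, −78 °C; Et3SiCl, −78 °C
Reagents that add atoms: chlorotriethylsilane, CC[Si](Cl)(CC)CC
Why: Kinetic deprotonation by the hindered, non-nucleophilic amide should take place at the ketone methyl group and not at the tertiary C7–H, the less acidic lactone CH2 or the acrylate, and O-silylation of that enolate gives the 1,1-disubstituted silyl enol ether.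

Step 10
Reactants: 16 tert-butyl (3R)-4-ethenyl-4-methyl-2-methylidene-3-{(2R,3S)-5-oxo-3-[1-(triethylsilyloxy)ethenyl]oxolan-2-yl}hex-5-enoate
Product: 17 tert-butyl 8-(triethylsilyloxy)elema-1,3,8-trien-12,6α-olid-15-oate (5αH,6βH,7αH,10β-methyl)
Conditions: Mo(N-2,6-iPr2C6H3)(CHCMe2Ph)(2,5-Me2C4H2N)(OAr*) (5 mol%; OAr* = 3,3'-dibromo-2'-(tert-butyldimethylsilyloxy)-5,5',6,6',7,7',8,8'-octahydro-1,1'-binaphth-2-olate, the antipode that gives 17), C6H6, 22 °C, slow N2 sweep to remove ethene
Reagents that add atoms: none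
Why: The molybdenum alkylidene exchanges onto one vinyl group of C10, adds across the enol ether C8=CH2 to give a metallacyclobutane and collapses to the cyclic silyl enol ether and Mo=CH2, which is released as ethene (ring-closing olefin metathesis). The closest known reactions are ring-closing metathesis of 1,1-disubstituted enol ethers, silyl enol ethers included, and the enantioselective ring closure of all-carbon quaternary divinyl carbons by stereogenic-at-molybdenum monoaryloxide pyrrolide alkylidenes. The six-membered carbocycle C5–C10 is closed by metathesis with the new C8=C9 double bond inside the ring, the vinyl CH becoming C9. The new stereocentre C10 results from the choice between the two diastereotopic vinyl groups, and this choice is made by the chiral metal centre with its bulky aryloxide, not by the substrate. The step needs the vinyl group whose reaction leaves the methyl group axial on the β face and the second vinyl group equatorial, trans to the C5 acrylate; the substrate contributes the trans-lactone, which fixes C6 and C7 so that each vinyl group can close only one half-chair, and the near-equal size of methyl and vinyl, which leaves little inherent bias for the catalyst to overcome. The 1,1-disubstituted, electron-poor acrylate and the lactone take no part, and the product holds the C8 ketone in masked form.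

Step 11
Reactants: 17 tert-butyl 8-(triethylsilyloxy)elema-1,3,8-trien-12,6α-olid-15-oate
Product: 18 tert-butyl 8-oxoelema-1,3-dien-12,6α-olid-15-oate
Conditions: 1 M HCl, THF, 0 °C; used directly
Reagents that add atoms: none
Why: Acid hydrolysis of the silyl enol ether protonates C9 and releases the C8 ketone without touching C7, and the short contact at 0 °C should keep the tert-butyl ester and the trans ring fusion intact.

Step 12
Reactants: 18 tert-butyl 8-oxoelema-1,3-dien-12,6α-olid-15-oate
Product: 19 tert-butyl 8β-hydroxyelema-1,3-dien-12,6α-olid-15-oate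
Conditions: NaBH4, MeOH–CH2Cl2, −40 °C
Reagents that add atoms: none
Why: In the chair locked by the trans-lactone the axial 10β-methyl group blocks the axial path to C8, so hydride should enter along the equatorial α path and give the axial 8β-alcohol (steric approach control as in cyclohexanones with a syn-axial methyl group), and borohydride is chosen because bulky trialkylborohydrides would also reduce the acrylate in conjugate fashion.

Step 13
Reactants: 19 tert-butyl 8β-hydroxyelema-1,3-dien-12,6α-olid-15-oate
Product: 20 tert-butyl 8β-(triethylsilyloxy)elema-1,3-dien-12,6α-olid-15-oate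
Conditions: Et3SiOSO2CF3, 2,6-lutidine, CH2Cl2, −78 to 0 °C
Reagents that add atoms: triethylsilyl trifluoromethanesulfonate, CC[Si](CC)(CC)OS(=O)(=O)C(F)(F)F
Why: The silyl triflate silylates even a hindered axial secondary alcohol, and the ether keeps O8 out of the enolate chemistry of the next step.

Step 14
Reactants: 20 tert-butyl 8β-(triethylsilyloxy)elema-1,3-dien-12,6α-olid-15-oate
Product: 23 tert-butyl 8β-(triethylsilyloxy)elema-1,3,11(13)-trien-12,6α-olid-15-oate, via Mannich base 21 (not isolated), via trimethylammonium iodide 22 (not isolated)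
Conditions: LiN(SiMe3)2, THF, −78 °C; Me2N=CH2 I (Eschenmoser's salt), −78 to 20 °C; MeI, THF, 20 °C; aq. NaHCO3
Reagents that add atoms: N,N-dimethylmethyleneiminium iodide, C=[N+](C)C.[I-]
Why: Mannich reaction of the lactone enolate (the only enolisable position left), quaternisation and elimination of trimethylamine is the standard α-methylenation of γ-lactones and creates C11=C13, the non-nucleophilic silylamide being used so that the acrylate is not attacked.

Step 15
Reactants: 23 tert-butyl 8β-(triethylsilyloxy)elema-1,3,11(13)-trien-12,6α-olid-15-oate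
Product: 24 tert-butyl 8β-hydroxyelema-1,3,11(13)-trien-12,6α-olid-15-oate
Conditions: HF·pyridine, THF, 0 to 20 °C
Reagents that add atoms: none
Why: Fluoride cleavage of the triethylsilyl ether under buffered acidic conditions frees O8 without conjugate addition to the two α-methylene carbonyl units.

Step 16
Reactants: 24 tert-butyl 8β-hydroxyelema-1,3,11(13)-trien-12,6α-olid-15-oate; 25 angelic acid
Product: 27 tert-butyl 8β-angeloyloxyelema-1,3,11(13)-trien-12,6α-olid-15-oate, via mixed Yamaguchi anhydride 26 (not isolated)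
Conditions: 25, 2,4,6-Cl3C6H2COCl, Et3N, toluene, 20 °C; then 24, toluene, 80 °C, no DMAP
Reagents that add atoms: none
Why: Yamaguchi-type mixed-anhydride esterification without a nucleophilic catalyst should acylate the axial alcohol at the less shielded angeloyl carbonyl and avoids the addition–elimination path that turns angelates into tiglates.

Step 17
Reactants: 27 tert-butyl 8β-angeloyloxyelema-1,3,11(13)-trien-12,6α-olid-15-oate
Product: 28 8β-angeloyloxyelema-1,3,11(13)-trien-12,6α-olid-15-oic acid (target)
Conditions: CF3CO2H, CH2Cl2, 0 °C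
Reagents that add atoms: none
Why: Acidolysis of the tert-butyl ester by loss of the tert-butyl cation frees the acrylic acid under conditions that the lactone, the angelate and the alkenes should tolerate.

**Compound list**

1 | (2Z)-3-methylpent-2-en-4-yn-1-ol | C#C/C(C)=C\CO | starting material
2 | (2Z)-3-methylpenta-2,4-dien-1-ol | C=C/C(C)=C\CO | intermediate
3 | itaconic anhydride (3-methylideneoxolane-2,5-dione) | C=C1CC(=O)OC1=O | starting material
4 | 4-[(2Z)-3-methylpenta-2,4-dien-1-yl] hydrogen 2-methylidenebutanedioate | C=C/C(C)=C\COC(=O)CC(=C)C(=O)O | intermediate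
5 | 1-tert-butyl 4-[(2Z)-3-methylpenta-2,4-dien-1-yl] 2-methylidenebutanedioate | C=C/C(C)=C\COC(=O)CC(=C)C(=O)OC(C)(C)C | intermediate
6 | boron ketene acetal of 5 on the (R,R)-diazaborolidine, drawn as the E(O) enolate | C=C/C(C)=C\CO/C(OB1N(S(=O)(=O)c2cc(cc(c2)C(F)(F)F)C(F)(F)F)[C@H](c2ccccc2)[C@@H](c2ccccc2)N1S(=O)(=O)c1cc(cc(c1)C(F)(F)F)C(F)(F)F)=C\C(=C)C(=O)OC(C)(C)C | intermediate
7 | acyloxyborane of acid 8 | C=CC(C)(C=C)[C@H](C(=C)C(=O)OC(C)(C)C)C(=O)OB1N(S(=O)(=O)c2cc(cc(c2)C(F)(F)F)C(F)(F)F)[C@H](c2ccccc2)[C@@H](c2ccccc2)N1S(=O)(=O)c1cc(cc(c1)C(F)(F)F)C(F)(F)F | intermediate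
8 | (2R)-2-[1-(tert-butoxycarbonyl)ethenyl]-3-ethenyl-3-methylpent-4-enoic acid | C=CC(C)(C=C)[C@H](C(=C)C(=O)OC(C)(C)C)C(=O)O | intermediate
9 | acyl imidazolide of 8 | C=CC(C)(C=C)[C@H](C(=C)C(=O)OC(C)(C)C)C(=O)n1ccnc1 | intermediate
10 | tert-butyl (3R)-4-ethenyl-3-(hydroxymethyl)-4-methyl-2-methylidenehex-5-enoate | C=CC(C)(C=C)[C@H](C(=C)C(=O)OC(C)(C)C)CO | intermediate
11 | tert-butyl (3R)-4-ethenyl-3-formyl-4-methyl-2-methylidenehex-5-enoate | C=CC(C)(C=C)[C@H](C(=C)C(=O)OC(C)(C)C)C=O | intermediate
12 | methyl levulinate (methyl 4-oxopentanoate) | CC(=O)CCC(=O)OC | starting material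
13 | methyl (3Z)-4-(trimethylsilyloxy)pent-3-enoate | C/C(O[Si](C)(C)C)=C/CC(=O)OC | intermediate
14 | aldol hydroxy ester, (5R,6R,7S) in elemane numbering: C6 hydroxyl, C7 acetyl and CH2CO2Me (its C7 epimer converges on 15) | C=CC(C)(C=C)[C@H](C(=C)C(=O)OC(C)(C)C)[C@@H](O)[C@H](CC(=O)OC)C(C)=O | intermediate
15 | tert-butyl (3R)-3-[(2R,3S)-3-acetyl-5-oxooxolan-2-yl]-4-ethenyl-4-methyl-2-methylidenehex-5-enoate (trans-lactone methyl ketone) | C=CC(C)(C=C)[C@H](C(=C)C(=O)OC(C)(C)C)[C@H]1OC(=O)C[C@@H]1C(C)=O | intermediate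
16 | tert-butyl (3R)-4-ethenyl-4-methyl-2-methylidene-3-{(2R,3S)-5-oxo-3-[1-(triethylsilyloxy)ethenyl]oxolan-2-yl}hex-5-enoate (metathesis precursor) | C=CC(C)(C=C)[C@H](C(=C)C(=O)OC(C)(C)C)[C@H]1OC(=O)C[C@@H]1C(=C)O[Si](CC)(CC)CC | intermediate
17 | tert-butyl 8-(triethylsilyloxy)elema-1,3,8-trien-12,6α-olid-15-oate (5αH,6βH,7αH,10β-methyl; metathesis product) | C=C[C@]1(C)C=C(O[Si](CC)(CC)CC)[C@H]2CC(=O)O[C@@H]2[C@H]1C(=C)C(=O)OC(C)(C)C | intermediate
18 | tert-butyl 8-oxoelema-1,3-dien-12,6α-olid-15-oate (5αH,6βH,7αH,10β-methyl) | C=C[C@]1(C)CC(=O)[C@H]2CC(=O)O[C@@H]2[C@H]1C(=C)C(=O)OC(C)(C)C | intermediate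
19 | tert-butyl 8β-hydroxyelema-1,3-dien-12,6α-olid-15-oate | C=C[C@]1(C)C[C@@H](O)[C@H]2CC(=O)O[C@@H]2[C@H]1C(=C)C(=O)OC(C)(C)C | intermediate
20 | tert-butyl 8β-(triethylsilyloxy)elema-1,3-dien-12,6α-olid-15-oate | C=C[C@]1(C)C[C@@H](O[Si](CC)(CC)CC)[C@H]2CC(=O)O[C@@H]2[C@H]1C(=C)C(=O)OC(C)(C)C | intermediate
21 | 11-(dimethylaminomethyl) derivative of 20 (C11 not assigned, lost in the elimination) | C=C[C@]1(C)C[C@@H](O[Si](CC)(CC)CC)[C@H]2C(CN(C)C)C(=O)O[C@@H]2[C@H]1C(=C)C(=O)OC(C)(C)C | intermediate
22 | trimethylammonium iodide of 21 | C=C[C@]1(C)C[C@@H](O[Si](CC)(CC)CC)[C@H]2C(C[N+](C)(C)C)C(=O)O[C@@H]2[C@H]1C(=C)C(=O)OC(C)(C)C.[I-] | intermediate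
23 | tert-butyl 8β-(triethylsilyloxy)elema-1,3,11(13)-trien-12,6α-olid-15-oate | C=C[C@]1(C)C[C@@H](O[Si](CC)(CC)CC)[C@H]2C(=C)C(=O)O[C@@H]2[C@H]1C(=C)C(=O)OC(C)(C)C | intermediate
24 | tert-butyl 8β-hydroxyelema-1,3,11(13)-trien-12,6α-olid-15-oate | C=C[C@]1(C)C[C@@H](O)[C@H]2C(=C)C(=O)O[C@@H]2[C@H]1C(=C)C(=O)OC(C)(C)C | intermediate
25 | angelic acid, (2Z)-2-methylbut-2-enoic acid | C/C=C(/C)C(=O)O | starting material
26 | angelic 2,4,6-trichlorobenzoic anhydride | C/C=C(/C)C(=O)OC(=O)c1c(Cl)cc(Cl)cc1Cl | intermediate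
27 | tert-butyl 8β-angeloyloxyelema-1,3,11(13)-trien-12,6α-olid-15-oate | C=C[C@]1(C)C[C@@H](OC(=O)/C(C)=C\C)[C@H]2C(=C)C(=O)O[C@@H]2[C@H]1C(=C)C(=O)OC(C)(C)C | intermediate
28 | 8β-angeloyloxyelema-1,3,11(13)-trien-12,6α-olid-15-oic acid, (5R,6R,7R,8R,10S) | C=C[C@]1(C)C[C@@H](OC(=O)/C(C)=C\C)[C@H]2C(=C)C(=O)O[C@@H]2[C@H]1C(=C)C(=O)O | target

**Count**

Total steps: 17. Longest linear sequence: 16 steps (steps 1–6 and 8–17, from 1); step 7 is a one-step branch from 12.

**Steps most likely to fail**

1. Step 10 (key step). Process at risk: incomplete discrimination between the two vinyl groups, so that both C10 epimers form, or stalling because the alkylidene has to load on a neopentyl-type alkene. Fallback, from 1 back to 18: C10 is set in the sigmatropic step, and the metathesis then has only one vinyl group to use.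
   - 1 is silylated on oxygen and on the alkyne terminus (EtMgBr, Me3SiCl, THF) to the bis-silyl compound F1. Dilute acid on work-up frees the alcohol to give (2Z)-3-methyl-5-(trimethylsilyl)pent-2-en-4-yn-1-ol F2.
   - F2 is carried, without semi-hydrogenation, through the operations of steps 2 and 3 to the hydrogen itaconate F3 and the tert-butyl diester F4.
   - The rearrangement of step 4 then runs through the boron ketene acetal F5 and the acyloxyborane F6 to the acid F7. In F7, C10 bears methyl, vinyl and silylethynyl groups and is a stereocentre fixed by the chair transition state (E(O) enolate, alkyne cis to the CH2O end; the (E)-enynol would be used if the enolate geometry proves to be the other one).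
   - The operations of steps 5, 6, 8 and 9 give the acyl imidazolide F8, the alcohol F9, the aldehyde F10, the aldol adduct F11, the keto lactone F12 and the triethylsilyl enol ether F13.
   - RuCl2(=CHPh)(PCy3)(1,3-dimesitylimidazolidin-2-ylidene), the second-generation Grubbs catalyst, in toluene at 60 °C closes the ring of F13 through its only vinyl group to the bicyclic enol ether F14. The hindered silylalkyne should stay out.
   - Bu4NF/AcOH removes both silyl groups to give the ethynyl ketone F15, and Lindlar semi-hydrogenation of F15 gives 18.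

2. Step 4. Process at risk: low facial selectivity of the boron enolate, or isomerisation of the itaconate to the conjugated mesaconate before it rearranges. Fallback, from 5 back to 8: the rearrangement is run without a chiral reagent and the acid is resolved.
   - LiN(SiMe3)2 and Me3SiCl (THF, −78 to 20 °C) convert 5 into the trimethylsilyl ketene acetal F16, which rearranges to the silyl ester F17. Aqueous work-up gives the racemic acid F18.
   - Crystallisation with the appropriate enantiomer of 1-phenylethylamine is expected to deliver the salt F19 of the (R)-acid as the less soluble diastereomer. Acidification returns 8.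

3. Step 16. Process at risk: slow acylation of the hindered axial alcohol and Z-to-E isomerisation of the angeloyl group during activation. Fallback, from 24 back to 27: the double bond of the ester is built after the acylation.
   - 24 is esterified with 2-[bis(2,2,2-trifluoroethoxy)phosphoryl]propanoic acid (EDC·HCl, DMAP, CH2Cl2) to the phosphonate ester F20.
   - Still–Gennari olefination of F20 with acetaldehyde (KN(SiMe3)2, 18-crown-6, THF, −78 °C) gives the (Z)-2-methylbut-2-enoate 27.

**Further compounds**

F1 | step 10 | trimethyl{[(2Z)-3-methyl-5-(trimethylsilyl)pent-2-en-4-yn-1-yl]oxy}silane | C[Si](C)(C)C#C/C(C)=C\CO[Si](C)(C)C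
F2 | step 10 | (2Z)-3-methyl-5-(trimethylsilyl)pent-2-en-4-yn-1-ol | C[Si](C)(C)C#C/C(C)=C\CO
F3 | step 10 | 4-[(2Z)-3-methyl-5-(trimethylsilyl)pent-2-en-4-yn-1-yl] hydrogen 2-methylidenebutanedioate | C[Si](C)(C)C#C/C(C)=C\COC(=O)CC(=C)C(=O)O
F4 | step 10 | 1-tert-butyl 4-[(2Z)-3-methyl-5-(trimethylsilyl)pent-2-en-4-yn-1-yl] 2-methylidenebutanedioate | C[Si](C)(C)C#C/C(C)=C\COC(=O)CC(=C)C(=O)OC(C)(C)C
F5 | step 10 | boron ketene acetal of F4 on the (R,R)-diazaborolidine (E(O) enolate) | C[Si](C)(C)C#C/C(C)=C\CO/C(OB1N(S(=O)(=O)c2cc(cc(c2)C(F)(F)F)C(F)(F)F)[C@H](c2ccccc2)[C@@H](c2ccccc2)N1S(=O)(=O)c1cc(cc(c1)C(F)(F)F)C(F)(F)F)=C\C(=C)C(=O)OC(C)(C)C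
F6 | step 10 | acyloxyborane of acid F7 | C=C[C@@](C)(C#C[Si](C)(C)C)[C@H](C(=C)C(=O)OC(C)(C)C)C(=O)OB1N(S(=O)(=O)c2cc(cc(c2)C(F)(F)F)C(F)(F)F)[C@H](c2ccccc2)[C@@H](c2ccccc2)N1S(=O)(=O)c1cc(cc(c1)C(F)(F)F)C(F)(F)F
F7 | step 10 | 2-[1-(tert-butoxycarbonyl)ethenyl]-3-ethenyl-3-methyl-5-(trimethylsilyl)pent-4-ynoic acid, C5 as in 8 and C10 as needed for 10β-methyl | C=C[C@@](C)(C#C[Si](C)(C)C)[C@H](C(=C)C(=O)OC(C)(C)C)C(=O)O
F8 | step 10 | acyl imidazolide of F7 | C=C[C@@](C)(C#C[Si](C)(C)C)[C@H](C(=C)C(=O)OC(C)(C)C)C(=O)n1ccnc1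
F9 | step 10 | primary alcohol from F7 | C=C[C@@](C)(C#C[Si](C)(C)C)[C@H](C(=C)C(=O)OC(C)(C)C)CO
F10 | step 10 | aldehyde from F9 | C=C[C@@](C)(C#C[Si](C)(C)C)[C@H](C(=C)C(=O)OC(C)(C)C)C=O
F11 | step 10 | aldol hydroxy ester from F10 and 13 | C=C[C@@](C)(C#C[Si](C)(C)C)[C@H](C(=C)C(=O)OC(C)(C)C)[C@@H](O)[C@H](CC(=O)OC)C(C)=O
F12 | step 10 | trans-lactone methyl ketone with the silylethynyl group on C10 | C=C[C@@](C)(C#C[Si](C)(C)C)[C@H](C(=C)C(=O)OC(C)(C)C)[C@H]1OC(=O)C[C@@H]1C(C)=O
F13 | step 10 | triethylsilyl enol ether of F12 | C=C[C@@](C)(C#C[Si](C)(C)C)[C@H](C(=C)C(=O)OC(C)(C)C)[C@H]1OC(=O)C[C@@H]1C(=C)O[Si](CC)(CC)CC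
F14 | step 10 | bicyclic triethylsilyl enol ether with 10α-(trimethylsilylethynyl) and 10β-methyl | C[Si](C)(C)C#C[C@]1(C)C=C(O[Si](CC)(CC)CC)[C@H]2CC(=O)O[C@@H]2[C@H]1C(=C)C(=O)OC(C)(C)C
F15 | step 10 | 10α-ethynyl analogue of ketone 18 | C#C[C@]1(C)CC(=O)[C@H]2CC(=O)O[C@@H]2[C@H]1C(=C)C(=O)OC(C)(C)C
F16 | step 4 | trimethylsilyl ketene acetal of 5 | C=C/C(C)=C\COC(O[Si](C)(C)C)=CC(=C)C(=O)OC(C)(C)C
F17 | step 4 | trimethylsilyl ester of the racemic acid | C=CC(C)(C=C)C(C(=C)C(=O)OC(C)(C)C)C(=O)O[Si](C)(C)C
F18 | step 4 | racemic 2-[1-(tert-butoxycarbonyl)ethenyl]-3-ethenyl-3-methylpent-4-enoic acid | C=CC(C)(C=C)C(C(=C)C(=O)OC(C)(C)C)C(=O)O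
F19 | step 4 | 1-phenylethylammonium salt of acid 8 (amine stereocentre left unspecified in the SMILES) | C=CC(C)(C=C)[C@H](C(=C)C(=O)OC(C)(C)C)C(=O)[O-].CC([NH3+])c1ccccc1
F20 | step 16 | 8β-{2-[bis(2,2,2-trifluoroethoxy)phosphoryl]propanoyloxy} ester of 24 | C=C[C@]1(C)C[C@@H](OC(=O)C(C)P(=O)(OCC(F)(F)F)OCC(F)(F)F)[C@H]2C(=C)C(=O)O[C@@H]2[C@H]1C(=C)C(=O)OC(C)(C)C
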